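**Assumption:** the SMILES is read as (6R,7S,8S,9S), 4E, 1(10) ring-cis, using germacrane numbering (C1–C10 ring, C11–C13 lactone, C14 ester carbon, C15 methyl). Reagents that bring no skeletal carbon are not numbered.

## Retrosynthetic overview

1. Polymatin A ⇐ O8-angeloylation and O9-desilylation of lactone 14 ⇐ Pd cyclocarbonylation (C12 from CO) of the 7-ethynyl-6,8-diol 13. The lactone is the last ring formed.
2. 13 ⇐ closure of the 10-membered carbocycle at C6–C7 by Pd(0)/InI umpolung of the cis-alkynyl epoxide in 12 onto the C6 enal (sets C6 and C7).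
3. 12 ⇐ hydroxyl-directed threo epoxidation of Z-enynol 8 ⇐ asymmetric Ni/Cr coupling (C9–C10) of α-iodoenoate 7 (from geranyl acetate) with (Z)-pent-2-en-4-ynal 3.
4. 3 ⇐ furfural by dearomative 2-furylcarbene ring opening. The five furfural carbons become C13≡C11–C7=C8–C9, the ring oxygen becomes O9, and the ring-locked Z alkene later encodes the C7/C8 relationship.

## Route

**Step 1**
Reactants: 1 furfural
Product: 2 furfural p-toluenesulfonylhydrazone
Conditions: TsNHNH2, MeOH, rt
Reagents that add atoms: p-toluenesulfonylhydrazide, Cc1ccc(cc1)S(=O)(=O)NN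
Why: Hydrazone condensation of an aromatic aldehyde gives the Bamford–Stevens precursor; no stereocentre.

**Step 2 (key step)**
Reactants: 2
Product: 3 (2Z)-pent-2-en-4-ynal
Conditions: NaH, THF, 0 °C; dry Na salt, flash vacuum pyrolysis 100→250 °C, 0.1 mmHg, −78 °C trap; use at once as a cold solution
Reagents that add atoms: none
Why: Bamford–Stevens decomposition gives 2-furyldiazomethane and then 2-furylcarbene, which undergoes the known carbene ring opening (C2–O cleavage forming C≡C and C=O) and so destroys the furan aromaticity; the alkene is Z because it was the ring C3=C4 bond, and the volatile product leaves the hot zone before it can isomerise.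

**Step 3**
Reactants: 4 geranyl acetate
Product: 5 (2E)-3-methyl-6-oxohex-2-en-1-yl acetate
Conditions: O3 (1.0 equiv), CH2Cl2–pyridine, −78 °C; Me2S
Reagents that add atoms: ozone, [O-][O+]=O
Why: Chemoselective ozonolysis: the 6,7-alkene is more electron-rich than the 2,3-alkene deactivated by the allylic acetate, and the E C4=C5 alkene is carried over from geraniol.

**Step 4**
Reactants: 5; 6 methyl (triphenylphosphoranylidene)acetate
Product: 7 methyl (2Z,6E)-8-acetoxy-2-iodo-6-methylocta-2,6-dienoate
Conditions: 6, NIS, CH2Cl2, −20 °C; then K2CO3, 5, rt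
Reagents that add atoms: N-iodosuccinimide, O=C1CCC(=O)N1I
Why: Iodination of the stabilised ylide gives Ph3P=C(I)CO2Me in situ, and its Wittig reaction with the unhindered aldehyde favours the isomer with the chain trans to CO2Me (the Z iodoenoate), which fixes the 1(10) geometry.

**Step 5**
Reactants: 7; 3 (1.5 equiv)
Product: 8 methyl (2E,6E)-8-acetoxy-2-[(1R,2Z)-1-hydroxypent-2-en-4-yn-1-yl]-6-methylocta-2,6-dienoate
Conditions: CrCl2 (cat.), NiCl2·DMP (cat.), Kishi chiral oxazoline–sulfonamide ligand, Mn, Cp2ZrCl2, LiCl, MeCN, 0 °C→rt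
Reagents that add atoms: none
Why: Catalytic asymmetric Nozaki–Hiyama–Kishi alkenylation: the alkenyl–Cr(III) species adds 1,2 to the enal with retention of the C1=C10 geometry and tolerates esters and the terminal alkyne, and the ligand enantiomer is chosen to give the carbinol shown (R here, which is 9S of the target).

**Step 6**
Reactants: 8
Product: 9 methyl (2E,6E)-8-acetoxy-2-{(S)-[(2R,3S)-3-ethynyloxiran-2-yl](hydroxy)methyl}-6-methylocta-2,6-dienoate (cis-epoxide, threo to O9)
Conditions: Ti(OiPr)4, TBHP, 4 Å MS, CH2Cl2, −20 °C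
Reagents that add atoms: tert-butyl hydroperoxide, CC(C)(C)OO
Why: Hydroxyl-directed Ti/TBHP epoxidation touches only the Z-enyne alkene of the allylic alcohol (not the enoate or the remote trisubstituted alkene), and A1,3 strain in the Z-allylic alcohol gives the threo epoxy alcohol, setting C8 and the cis-epoxide carbon C7 from C9.

**Step 7**
Reactants: 9
Product: 10 methyl (2E,6E)-8-acetoxy-2-{(S)-[(tert-butyldimethylsilyl)oxy][(2S,3S)-3-ethynyloxiran-2-yl]methyl}-6-methylocta-2,6-dienoate
Conditions: TBSOTf, 2,6-lutidine, CH2Cl2, −78 °C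
Reagents that add atoms: TBSOTf, CC(C)(C)[Si](C)(C)OS(=O)(=O)C(F)(F)F
Why: Low-temperature silylation protects O9, which blocks Payne rearrangement in step 8 and differentiates O9 from O8 later; the epoxide survives at −78 °C.

**Step 8**
Reactants: 10
Product: 11, the 8-hydroxy analogue of 10 (allylic alcohol at C6)
Conditions: K2CO3, MeOH, 0 °C
Reagents that add atoms: none
Why: Mild methanolysis removes only the acetate; the methyl ester is degenerate under these conditions, and the silyl ether, epoxide and alkyne are stable.

**Step 9**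
Reactants: 11
Product: 12 methyl (2E,6E)-2-{(S)-[(tert-butyldimethylsilyl)oxy][(2S,3S)-3-ethynyloxiran-2-yl]methyl}-6-methyl-8-oxoocta-2,6-dienoate
Conditions: MnO2, CH2Cl2, rt
Reagents that add atoms: none
Why: MnO2 oxidises only the allylic alcohol, giving the (E)-enal without touching the epoxide, alkyne or silyl ether.

**Step 10**
Reactants: 12
Product: 13 methyl (1E,5E,7R,8S,9S,10S)-10-[(tert-butyldimethylsilyl)oxy]-8-ethynyl-7,9-dihydroxy-5-methylcyclodeca-1,5-diene-1-carboxylate (germacrane numbering: 6α-OH, 7β-ethynyl, 8β-OH, 9α-OTBS)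
Conditions: Pd(PPh3)4 (10 mol%), InI (2 equiv), THF–HMPA 4:1, rt, syringe-pump addition to 2 mM
Reagents that add atoms: none
Why: Proposed new method: Pd(0) opens the alkynyl epoxide anti-SN2′ to an allenyl-Pd alkoxide, InI transmetalates it to a nucleophilic allenylindium, and this adds intramolecularly to the C6 aldehyde through a cyclic SE2′ transition state to give the homopropargylic alcohol. The net result is inversion at C7 (so the cis-epoxide from the Z alkene gives the 7,8 relationship of the target), an anti C6/C7 relationship, and O8 released as the free alcohol. The closest known reactions are the intermolecular Pd/InI umpolung of propargylic mesylates and ethynyl three-membered rings and Cr-mediated Barbier macrocyclisations to germacranolides.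

**Step 11**
Reactants: 13
Product: 14, 9-O-TBS-8-deangeloyl-polymatin A ((6R,7R,8S,9S); trans-fused 6α,12-olide, free 8β-OH)
Conditions: PdCl2 (5 mol%), PPh3, SnCl2, CO (7 atm), MeCN, 75 °C
Reagents that add atoms: carbon monoxide, [C-]#[O+]
Why: Pd-catalysed cyclocarbonylation of a homopropargylic alcohol (alkoxycarbonyl-Pd at O6, syn-insertion of the alkyne, protonolysis) builds the α-methylene-γ-lactone with C12 from CO; the less hindered O6 is expected to react in preference to O8, which is flanked by the OTBS group; no stereocentre changes.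

**Step 12**
Reactants: 14; 15 angelic acid
Product: 16, 9-O-TBS-polymatin A ((6R,7S,8S,9S))
Conditions: 15, 2,4,6-trichlorobenzoyl chloride, Et3N, toluene, rt→80 °C (no DMAP)
Reagents that add atoms: none beyond reactant 15
Why: Yamaguchi-type mixed-anhydride esterification without DMAP acylates the only free hydroxyl (O8) while avoiding angelate-to-tiglate isomerisation.

**Step 13**
Reactants: 16
Product: 17 polymatin A
Conditions: HF·pyridine, pyridine–THF, 0 °C→rt
Reagents that add atoms: none
Why: Buffered, non-basic desilylation frees O9 without 8→9 acyl migration or conjugate addition to the α-methylene lactone.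

## Compound list

1 | furfural | O=Cc1ccco1 | starting material
2 | furfural p-toluenesulfonylhydrazone | Cc1ccc(cc1)S(=O)(=O)N/N=C/c1ccco1 | intermediate
3 | (2Z)-pent-2-en-4-ynal | O=C/C=C\C#C | intermediate
4 | geranyl acetate | CC(=O)OC/C=C(\C)CCC=C(C)C | starting material
5 | (2E)-3-methyl-6-oxohex-2-en-1-yl acetate | CC(=O)OC/C=C(\C)CCC=O | intermediate
6 | methyl (triphenylphosphoranylidene)acetate | COC(=O)C=P(c1ccccc1)(c1ccccc1)c1ccccc1 | starting material
7 | methyl (2Z,6E)-8-acetoxy-2-iodo-6-methylocta-2,6-dienoate | CC(=O)OC/C=C(\C)CC/C=C(/C(=O)OC)I | intermediate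
8 | methyl (2E,6E)-8-acetoxy-2-[(1R,2Z)-1-hydroxypent-2-en-4-yn-1-yl]-6-methylocta-2,6-dienoate | CC(=O)OC/C=C(\C)CC/C=C(/C(=O)OC)[C@H](O)/C=C\C#C | intermediate
9 | threo cis-epoxy alcohol (name in step 6) | CC(=O)OC/C=C(\C)CC/C=C(/C(=O)OC)[C@H](O)[C@H]1O[C@H]1C#C | intermediate
10 | O9-TBS ether of 9 | CC(=O)OC/C=C(\C)CC/C=C(/C(=O)OC)[C@H](O[Si](C)(C)C(C)(C)C)[C@H]1O[C@H]1C#C | intermediate
11 | C6 allylic alcohol (deacetylated 10) | OC/C=C(\C)CC/C=C(/C(=O)OC)[C@H](O[Si](C)(C)C(C)(C)C)[C@H]1O[C@H]1C#C | intermediate
12 | C6 enal (name in step 9) | O=C/C=C(\C)CC/C=C(/C(=O)OC)[C@H](O[Si](C)(C)C(C)(C)C)[C@H]1O[C@H]1C#C | intermediate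
13 | macrocyclic 7-ethynyl-6,8-diol (name in step 10) | O[C@@H]1/C=C(\C)CC/C=C(/C(=O)OC)[C@H](O[Si](C)(C)C(C)(C)C)[C@@H](O)[C@H]1C#C | intermediate
14 | 9-O-TBS-8-deangeloyl-polymatin A | C=C1C(=O)O[C@@H]2/C=C(\C)CC/C=C(/C(=O)OC)[C@H](O[Si](C)(C)C(C)(C)C)[C@@H](O)[C@@H]12 | intermediate
15 | angelic acid ((Z)-2-methylbut-2-enoic acid) | C/C=C(/C)C(=O)O | starting material
16 | 9-O-TBS-polymatin A | C=C1C(=O)O[C@@H]2/C=C(\C)CC/C=C(/C(=O)OC)[C@H](O[Si](C)(C)C(C)(C)C)[C@@H](OC(=O)/C(C)=C\C)[C@@H]12 | intermediate
17 | polymatin A | C=C1C(=O)O[C@@H]2/C=C(\C)CC/C=C(/C(=O)OC)[C@H](O)[C@@H](OC(=O)/C(C)=C\C)[C@@H]12 | target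

## Summary

**Total steps:** 13.
**Longest linear sequence:** 11 (steps 3–13 from geranyl acetate, or 1, 2, 5–13 from furfural).

**Steps most likely to fail:**

- **Step 10 (macrocyclic Pd/In propargylation).** Ring closure, C6 selectivity and possible O9→O8 silyl migration are untested. Fallback: form C6–C7 intermolecularly first, then close the ring at C9–C10 instead. The coupling partners would be the TBS ether of the Sharpless-derived cis-epoxide of (Z)-pent-2-en-4-yn-1-ol (from NaBH4 reduction of 3) and an enal carrying C1 as an acetal. After lactone and angelate installation, the α-iodoenoate is built and the ring closed by intramolecular Ni/Cr coupling onto a C9 aldehyde.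
- **Step 5 (asymmetric Ni/Cr coupling with the sensitive Z-enynal).** Enantioselectivity with an α-iodoenoate is unproven and 3 may isomerise. Fallback: give up the asymmetric C–C coupling. Add the alkenylmagnesium from 7 (iPrMgCl·LiCl, −78 °C) to 3 racemically, oxidise to the cross-conjugated ketone, and set C9 by CBS reduction.
- **Step 11 (lactonisation regiochemistry, O6 versus O8).** Fallback: replace cyclocarbonylation with Pd-catalysed Markovnikov hydrocarboxylation of the alkyne to the 2-substituted acrylic acid, then acid-catalysed lactonisation under equilibrating conditions, which should favour the trans-fused 6,12-olide.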